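**Retrosynthetic overview**
- The target ⇒ benzofuran A is closed last by C–O bond formation (asymmetric hydroalkoxylation of a triarylethene); benzofuran B is closed the same way one step earlier with the mirror-image catalyst.
- The bis-triarylethene ⇒ two Negishi couplings on 4-(2,2-dibromoethenyl)phenyl benzoate: first the brominated oxolane core, then the catechol-derived aryl unit.
- Catechol unit ⇒ 3,5-dibromocatechol + the vinyl bromide made from silylated resveratrol by bromination/dehydrobromination.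
- Oxolane core ⇒ reduction and C–O cyclodehydration of a meso-1,4-diketone ⇒ alkylation of a deoxybenzoin enolate with its own alpha-bromide, both made from silylated resveratrol.
- Ring order: oxolane, then benzofuran B, then benzofuran A.

Assumption: the target is the SMILES exactly as written (its second benzofuran is a 7-hydroxy-2,3-dihydrobenzofuran-5-yl unit), and 3,5-dibromobenzene-1,2-diol and 4-formylphenyl benzoate are bought.

TBS = tert-butyldimethylsilyl; TBSO = tert-butyldimethylsilyloxy.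

Step 1
Reactants: 1 resveratrol
Product: 2 tris-TBS resveratrol
Conditions: TBSCl, imidazole, DMF, 25 °C
Reagents that add atoms: tert-butyldimethylsilyl chloride CC(C)(C)[Si](C)(C)Cl
Why: Imidazole-promoted silylation of all three phenols masks the acidic OH groups for the organometallic steps; no stereocentre is formed.

Step 2
Reactants: 2 tris-TBS resveratrol
Product: 3 alpha-bromo ketone
Conditions: NBS (1.05 equiv), DMSO, 25 °C
Reagents that add atoms: dimethyl sulfoxide CS(C)=O; N-bromosuccinimide O=C1CCC(=O)N1Br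
Why: NBS/DMSO bromo-oxidation (bromonium opening by DMSO at the carbon next to the electron-rich 4-silyloxyphenyl ring, then Kornblum-type collapse of the alkoxysulfonium salt) puts the carbonyl on that carbon and the bromine on the carbon bearing the 3,5-disilyloxyphenyl ring; the product is racemic and its stereocentre is not carried on.

Step 3
Reactants: 3 alpha-bromo ketone
Product: 4 deoxybenzoin ketone
Conditions: Zn dust, AcOH, THF, 25 °C (on about half of the batch of 3)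
Reagents that add atoms: none
Why: Zinc/acetic acid reductive dehalogenation of an alpha-halo ketone through the zinc enolate gives the deoxybenzoin; aryl silyl ethers survive, and no stereocentre remains.

Step 4
Reactants: 4 deoxybenzoin ketone; 3 alpha-bromo ketone
Product: 6 meso-diketone, via lithium enolate 5 (not isolated)
Conditions: LiN(i-Pr)2, THF, −78 °C; then 3, THF/DMPU, −78 to 0 °C; then DBU (10 mol %), toluene, 40 °C; crystallise (hexane/EtOH)
Reagents that add atoms: lithium diisopropylamide [Li]N(C(C)C)C(C)C (its lithium is found only in 5)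
Why: Enolate alkylation with an alpha-bromo ketone (the classical bidesyl-type 1,4-diketone synthesis) joins the two benzylic carbons, and any bromine-transfer pathway only regenerates the same two partners; the acidic alpha-centres are then equilibrated with DBU in an aprotic solvent (which spares the aryl silyl ethers) and the less soluble meso isomer is collected, which fixes the erythro relation that becomes the 3,4-cis pair of the oxolane.

Step 5
Reactants: 6 meso-diketone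
Product: 8 meso-oxolane, via meso-diol 7 (not isolated)
Conditions: NaBH4, THF/MeOH, 0 °C; then camphorsulfonic acid (10 mol %), CH2Cl2, 0 °C
Reagents that add atoms: none
Why: Borohydride reduction then acid-catalysed SN1 cyclodehydration (C–O bond formation through a 4-silyloxybenzylic cation) closes the oxolane reversibly at C2 and C5, so both aryl groups settle trans to their neighbours while C3 and C4 keep the cis relation from 6.

Step 6
Reactants: 8 meso-oxolane
Product: 9 bromo-oxolane (racemate)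
Conditions: NBS (1.0 equiv), MeCN/CH2Cl2, −20 °C
Reagents that add atoms: N-bromosuccinimide O=C1CCC(=O)N1Br
Why: Electrophilic aromatic bromination goes to the doubly activated position para to one silyloxy group and next to the oxolane on one of the two equivalent resorcinol rings; the product is racemic, and the series with the wrong oxolane is removed as a diastereomer at step 15.

Step 7
Reactants: 2 tris-TBS resveratrol
Product: 11 bromostilbene, via erythro-dibromide 10 (not isolated)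
Conditions: Br2, CH2Cl2, −78 °C; then DBU, −78 to 25 °C
Reagents that add atoms: bromine BrBr
Why: Bromine addition then dehydrobromination, in which bromide leaves from the 4-silyloxybenzylic carbon and the more acidic hydrogen from the other carbon, leaves the vinyl bromine on the carbon carrying the 3,5-disilyloxyphenyl ring; alkene geometry is of no consequence later.

Step 8
Reactants: 12 3,5-dibromocatechol
Product: 13 bis-TBS dibromocatechol
Conditions: TBSCl, imidazole, DMF, 25 °C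
Reagents that add atoms: tert-butyldimethylsilyl chloride CC(C)(C)[Si](C)(C)Cl
Why: Standard silylation of both catechol hydroxyls; no stereocentre is formed.

Step 9
Reactants: 13 bis-TBS dibromocatechol; 11 bromostilbene
Product: 16 bromo-triarylethene, via aryllithium 14 (not isolated), via arylzinc chloride 15 (not isolated)
Conditions: n-BuLi (1.0 equiv), Et2O, −78 °C; ZnCl2, THF, −78 °C; then 11, Pd(PPh3)4 (5 mol %), THF, 50 °C
Reagents that add atoms: n-butyllithium [Li]CCCC (its lithium is found only in 14); zinc dichloride Cl[Zn]Cl (its zinc and chlorine are found only in 15)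
Why: Bromine–lithium exchange is fastest at the bromine flanked by a silyloxy group (as in 2,4-dibromoanisoles), transmetalation to zinc at −78 °C forestalls silyl migration, and Negishi coupling with a triphenylphosphine catalyst inserts into the vinyl bromide faster than into the electron-rich aryl bromide, so the triarylethene forms with the second aryl bromine untouched.

Step 10
Reactants: 17 4-formylphenyl benzoate
Product: 18 dibromoalkene
Conditions: CBr4, PPh3, CH2Cl2, 0 °C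
Reagents that add atoms: carbon tetrabromide BrC(Br)(Br)Br
Why: Ramirez dibromo-olefination (first stage of the Corey–Fuchs sequence) of the aldehyde; the benzoate is inert to the phosphorus ylide.

Step 11
Reactants: 9 bromo-oxolane (racemate); 18 dibromoalkene
Product: 21 bromoalkene, via aryllithium 19 (not isolated), via arylzinc chloride 20 (not isolated)
Conditions: t-BuLi (2.0 equiv), THF, −78 °C; ZnCl2; then 18 (1.5 equiv), Pd(PPh3)4 (5 mol %), THF, 25 to 40 °C
Reagents that add atoms: tert-butyllithium [Li]C(C)(C)C (its lithium is found only in 19); zinc dichloride Cl[Zn]Cl (its zinc and chlorine are found only in 20)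
Why: Negishi coupling of a 1,1-dibromoalkene takes place selectively at the less hindered bromine trans to the aryl group and gives the Z bromoalkene; aryl benzoates tolerate arylzinc halides.

Step 12
Reactants: 16 bromo-triarylethene; 21 bromoalkene
Product: 24 silylated bis-alkene, via aryllithium 22 (not isolated), via arylzinc chloride 23 (not isolated)
Conditions: t-BuLi (2.0 equiv), THF, −78 °C; ZnCl2; then 21, Pd(P(t-Bu)3)2 (5 mol %), THF/NMP, 60 °C
Reagents that add atoms: tert-butyllithium [Li]C(C)(C)C (its lithium is found only in 22); zinc dichloride Cl[Zn]Cl (its zinc and chlorine are found only in 23)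
Why: A second Negishi coupling at the remaining vinyl bromide with a bulky zerovalent palladium catalyst completes the second triarylethene; alkene geometry is irrelevant because both alkenes are protonated later.

Step 13
Reactants: 24 silylated bis-alkene
Product: 25 undecaphenol bis-alkene
Conditions: Bu4NF, AcOH, THF, 0 °C
Reagents that add atoms: none
Why: Buffered fluoride desilylation cleaves the eleven aryl silyl ethers and leaves the benzoate, the oxolane and both alkenes untouched.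

Step 14
Reactants: 25 undecaphenol bis-alkene
Product: 27 benzofuran B phenol, via benzofuran B benzoate 26 (not isolated)
Conditions: 3,3′-bis(2,4,6-triisopropylphenyl)-BINOL N-triflylphosphoramide (10 mol %, one enantiomer, whichever gives 26), MeCN/CHCl3, 0 °C; then K2CO3, MeOH, 0 °C, under argon
Reagents that add atoms: none
Why: Proposed new method: chiral Brønsted acid-catalysed asymmetric intramolecular hydroalkoxylation of a 2-[1-aryl-2-(4-hydroxyphenyl)vinyl]phenol. The bifunctional acid hydrogen-bonds the 4-hydroxyphenyl group and delivers a proton to the alkene carbon bearing the two aryl groups, giving a catalyst-bound para-quinone methide that the neighbouring catechol oxygen attacks (oxa-1,6-addition, C–O bond formation); C3 is set in the protonation and C2 trans to it, aiming at (2R,3R), with the catalyst enantiomer to be settled on a model triarylethene. Only the alkene with a free para-hydroxyl can close (the other is masked as the benzoate and any protonation there is reversible; the benzoate is then freed by methanolysis). The closest known reactions are chiral phosphoric acid-catalysed additions to in situ para-quinone methides, formal cycloadditions of para-hydroxystyrenes, and the achiral acid cyclisation of 2-hydroxystilbenes.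

Step 15
Reactants: 27 benzofuran B phenol
Product: 28 target
Conditions: 3,3′-bis(2,4,6-triisopropylphenyl)-BINOL N-triflylphosphoramide (10 mol %, as the single enantiomer that gives 28), MeCN/CHCl3, 0 to 25 °C; preparative HPLC
Reagents that add atoms: none
Why: Proposed new method: the same asymmetric hydroalkoxylation with the mirror-image catalyst, because the two benzofurans have opposite handedness. The resorcinol oxygen attacks the para-quinone methide tautomer of the remaining triarylethene and sets C2 and C3 of benzofuran A as (2S,3S), trans. Because 9 was racemic, 28 forms beside one diastereomer that carries the mirror-image oxolane, which is removed by HPLC, so at most half of 27 can become 28. The closest known reactions are those named in step 14.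

**Compound list**
1 | resveratrol, (E)-5-[2-(4-hydroxyphenyl)ethenyl]benzene-1,3-diol | Oc1ccc(/C=C/c2cc(O)cc(O)c2)cc1 | starting material
2 | (E)-3,4′,5-tris(TBSO)stilbene | CC(C)(C)[Si](C)(C)Oc1ccc(/C=C/c2cc(O[Si](C)(C)C(C)(C)C)cc(O[Si](C)(C)C(C)(C)C)c2)cc1 | intermediate
3 | 2-bromo-2-[3,5-bis(TBSO)phenyl]-1-[4-(TBSO)phenyl]ethan-1-one (racemic) | CC(C)(C)[Si](C)(C)Oc1ccc(C(=O)C(Br)c2cc(O[Si](C)(C)C(C)(C)C)cc(O[Si](C)(C)C(C)(C)C)c2)cc1 | intermediate
4 | 2-[3,5-bis(TBSO)phenyl]-1-[4-(TBSO)phenyl]ethan-1-one | CC(C)(C)[Si](C)(C)Oc1ccc(C(=O)Cc2cc(O[Si](C)(C)C(C)(C)C)cc(O[Si](C)(C)C(C)(C)C)c2)cc1 | intermediate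
5 | lithium (Z)-enolate of 4 | [Li]O/C(c1ccc(O[Si](C)(C)C(C)(C)C)cc1)=C\c1cc(O[Si](C)(C)C(C)(C)C)cc(O[Si](C)(C)C(C)(C)C)c1 | intermediate
6 | meso-(2R,3S)-2,3-bis[3,5-bis(TBSO)phenyl]-1,4-bis[4-(TBSO)phenyl]butane-1,4-dione | CC(C)(C)[Si](C)(C)Oc1ccc(cc1)C(=O)[C@@H](c1cc(O[Si](C)(C)C(C)(C)C)cc(O[Si](C)(C)C(C)(C)C)c1)[C@@H](c1cc(O[Si](C)(C)C(C)(C)C)cc(O[Si](C)(C)C(C)(C)C)c1)C(=O)c1ccc(O[Si](C)(C)C(C)(C)C)cc1 | intermediate
7 | (2R,3S)-2,3-bis[3,5-bis(TBSO)phenyl]-1,4-bis[4-(TBSO)phenyl]butane-1,4-diol (mixture of carbinol epimers) | CC(C)(C)[Si](C)(C)Oc1ccc(cc1)C(O)[C@@H](c1cc(O[Si](C)(C)C(C)(C)C)cc(O[Si](C)(C)C(C)(C)C)c1)[C@@H](c1cc(O[Si](C)(C)C(C)(C)C)cc(O[Si](C)(C)C(C)(C)C)c1)C(O)c1ccc(O[Si](C)(C)C(C)(C)C)cc1 | intermediate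
8 | meso-(2R,3S,4R,5S)-3,4-bis[3,5-bis(TBSO)phenyl]-2,5-bis[4-(TBSO)phenyl]oxolane (2,3-trans, 3,4-cis, 4,5-trans) | CC(C)(C)[Si](C)(C)Oc1cc(O[Si](C)(C)C(C)(C)C)cc(c1)[C@@H]1[C@H](c2cc(O[Si](C)(C)C(C)(C)C)cc(O[Si](C)(C)C(C)(C)C)c2)[C@@H](c2ccc(O[Si](C)(C)C(C)(C)C)cc2)O[C@H]1c1ccc(O[Si](C)(C)C(C)(C)C)cc1 | intermediate
9 | rac-(2R,3S,4R,5S)-3-[2-bromo-3,5-bis(TBSO)phenyl]-4-[3,5-bis(TBSO)phenyl]-2,5-bis[4-(TBSO)phenyl]oxolane (the enantiomer drawn leads to 28) | Brc1c(O[Si](C)(C)C(C)(C)C)cc(O[Si](C)(C)C(C)(C)C)cc1[C@@H]1[C@H](c2cc(O[Si](C)(C)C(C)(C)C)cc(O[Si](C)(C)C(C)(C)C)c2)[C@@H](c2ccc(O[Si](C)(C)C(C)(C)C)cc2)O[C@H]1c1ccc(O[Si](C)(C)C(C)(C)C)cc1 | intermediate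
10 | erythro-1,2-dibromo-1-[4-(TBSO)phenyl]-2-[3,5-bis(TBSO)phenyl]ethane (racemic) | CC(C)(C)[Si](C)(C)Oc1ccc([C@H](Br)[C@H](Br)c2cc(O[Si](C)(C)C(C)(C)C)cc(O[Si](C)(C)C(C)(C)C)c2)cc1 | intermediate
11 | (E)-1-bromo-1-[3,5-bis(TBSO)phenyl]-2-[4-(TBSO)phenyl]ethene | CC(C)(C)[Si](C)(C)Oc1ccc(/C=C(/Br)c2cc(O[Si](C)(C)C(C)(C)C)cc(O[Si](C)(C)C(C)(C)C)c2)cc1 | intermediate
12 | 3,5-dibromobenzene-1,2-diol | Oc1cc(Br)cc(Br)c1O | starting material
13 | 3,5-dibromo-1,2-bis(TBSO)benzene | CC(C)(C)[Si](C)(C)Oc1cc(Br)cc(Br)c1O[Si](C)(C)C(C)(C)C | intermediate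
14 | [5-bromo-2,3-bis(TBSO)phenyl]lithium | CC(C)(C)[Si](C)(C)Oc1cc(Br)cc([Li])c1O[Si](C)(C)C(C)(C)C | intermediate
15 | [5-bromo-2,3-bis(TBSO)phenyl]zinc chloride | CC(C)(C)[Si](C)(C)Oc1cc(Br)cc([Zn]Cl)c1O[Si](C)(C)C(C)(C)C | intermediate
16 | (E)-5-bromo-1,2-bis(TBSO)-3-{1-[3,5-bis(TBSO)phenyl]-2-[4-(TBSO)phenyl]ethenyl}benzene | Brc1cc(O[Si](C)(C)C(C)(C)C)c(O[Si](C)(C)C(C)(C)C)c(/C(c2cc(O[Si](C)(C)C(C)(C)C)cc(O[Si](C)(C)C(C)(C)C)c2)=C/c2ccc(O[Si](C)(C)C(C)(C)C)cc2)c1 | intermediate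
17 | 4-formylphenyl benzoate | O=Cc1ccc(OC(=O)c2ccccc2)cc1 | starting material
18 | 4-(2,2-dibromoethenyl)phenyl benzoate | BrC(Br)=Cc1ccc(OC(=O)c2ccccc2)cc1 | intermediate
19 | aryllithium from 9 (lithium in place of bromine; racemic) | [Li]c1c(O[Si](C)(C)C(C)(C)C)cc(O[Si](C)(C)C(C)(C)C)cc1[C@@H]1[C@H](c2cc(O[Si](C)(C)C(C)(C)C)cc(O[Si](C)(C)C(C)(C)C)c2)[C@@H](c2ccc(O[Si](C)(C)C(C)(C)C)cc2)O[C@H]1c1ccc(O[Si](C)(C)C(C)(C)C)cc1 | intermediate
20 | arylzinc chloride from 9 (ZnCl in place of bromine; racemic) | Cl[Zn]c1c(O[Si](C)(C)C(C)(C)C)cc(O[Si](C)(C)C(C)(C)C)cc1[C@@H]1[C@H](c2cc(O[Si](C)(C)C(C)(C)C)cc(O[Si](C)(C)C(C)(C)C)c2)[C@@H](c2ccc(O[Si](C)(C)C(C)(C)C)cc2)O[C@H]1c1ccc(O[Si](C)(C)C(C)(C)C)cc1 | intermediate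
21 | 4-{(Z)-2-bromo-2-[2-((2R,3S,4R,5S)-4-[3,5-bis(TBSO)phenyl]-2,5-bis[4-(TBSO)phenyl]oxolan-3-yl)-4,6-bis(TBSO)phenyl]ethenyl}phenyl benzoate (racemic; enantiomer drawn leads to 28) | O=C(Oc1ccc(/C=C(/c2c(O[Si](C)(C)C(C)(C)C)cc(O[Si](C)(C)C(C)(C)C)cc2[C@@H]2[C@H](c3cc(O[Si](C)(C)C(C)(C)C)cc(O[Si](C)(C)C(C)(C)C)c3)[C@@H](c3ccc(O[Si](C)(C)C(C)(C)C)cc3)O[C@H]2c2ccc(O[Si](C)(C)C(C)(C)C)cc2)Br)cc1)c1ccccc1 | intermediate
22 | aryllithium from 16 (lithium in place of bromine) | [Li]c1cc(O[Si](C)(C)C(C)(C)C)c(O[Si](C)(C)C(C)(C)C)c(/C(c2cc(O[Si](C)(C)C(C)(C)C)cc(O[Si](C)(C)C(C)(C)C)c2)=C/c2ccc(O[Si](C)(C)C(C)(C)C)cc2)c1 | intermediate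
23 | arylzinc chloride from 16 (ZnCl in place of bromine) | Cl[Zn]c1cc(O[Si](C)(C)C(C)(C)C)c(O[Si](C)(C)C(C)(C)C)c(/C(c2cc(O[Si](C)(C)C(C)(C)C)cc(O[Si](C)(C)C(C)(C)C)c2)=C/c2ccc(O[Si](C)(C)C(C)(C)C)cc2)c1 | intermediate
24 | silylated bis-alkene: 21 with the vinyl bromine replaced by the 3,4-bis(TBSO)-5-{(E)-1-[3,5-bis(TBSO)phenyl]-2-[4-(TBSO)phenyl]ethenyl}phenyl group; both alkenes E, oxolane (2R,3S,4R,5S) (racemic; enantiomer drawn leads to 28) | O=C(Oc1ccc(/C=C(/c2c(O[Si](C)(C)C(C)(C)C)cc(O[Si](C)(C)C(C)(C)C)cc2[C@@H]2[C@H](c3cc(O[Si](C)(C)C(C)(C)C)cc(O[Si](C)(C)C(C)(C)C)c3)[C@@H](c3ccc(O[Si](C)(C)C(C)(C)C)cc3)O[C@H]2c2ccc(O[Si](C)(C)C(C)(C)C)cc2)c2cc(O[Si](C)(C)C(C)(C)C)c(O[Si](C)(C)C(C)(C)C)c(/C(c3cc(O[Si](C)(C)C(C)(C)C)cc(O[Si](C)(C)C(C)(C)C)c3)=C/c3ccc(O[Si](C)(C)C(C)(C)C)cc3)c2)cc1)c1ccccc1 | intermediate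
25 | undecaphenol bis-alkene: 24 with all eleven TBSO groups as OH, benzoate kept (racemic; enantiomer drawn leads to 28) | O=C(Oc1ccc(/C=C(/c2c(O)cc(O)cc2[C@@H]2[C@H](c3cc(O)cc(O)c3)[C@@H](c3ccc(O)cc3)O[C@H]2c2ccc(O)cc2)c2cc(O)c(O)c(/C(c3cc(O)cc(O)c3)=C/c3ccc(O)cc3)c2)cc1)c1ccccc1 | intermediate
26 | benzofuran B benzoate: 25 with the catechol-side alkene closed to the (2R,3R)-trans-2-(4-hydroxyphenyl)-3-(3,5-dihydroxyphenyl)-7-hydroxy-2,3-dihydrobenzofuran (1:1 pair of diastereomers in the oxolane; the one drawn leads to 28) | O=C(Oc1ccc(/C=C(/c2c(O)cc(O)cc2[C@@H]2[C@H](c3cc(O)cc(O)c3)[C@@H](c3ccc(O)cc3)O[C@H]2c2ccc(O)cc2)c2cc(O)c3c(c2)[C@@H](c2cc(O)cc(O)c2)[C@H](c2ccc(O)cc2)O3)cc1)c1ccccc1 | intermediate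
27 | benzofuran B phenol: 26 with the benzoate cleaved to the free 4-hydroxyphenyl group (1:1 pair of diastereomers in the oxolane; the one drawn leads to 28) | Oc1ccc(/C=C(/c2c(O)cc(O)cc2[C@@H]2[C@H](c3cc(O)cc(O)c3)[C@@H](c3ccc(O)cc3)O[C@H]2c2ccc(O)cc2)c2cc(O)c3c(c2)[C@@H](c2cc(O)cc(O)c2)[C@H](c2ccc(O)cc2)O3)cc1 | intermediate
28 | (2S,3S)-3-[(2R,3R)-3-(3,5-dihydroxyphenyl)-7-hydroxy-2-(4-hydroxyphenyl)-2,3-dihydro-1-benzofuran-5-yl]-4-[(2R,3S,4R,5S)-4-(3,5-dihydroxyphenyl)-2,5-bis(4-hydroxyphenyl)oxolan-3-yl]-2-(4-hydroxyphenyl)-2,3-dihydro-1-benzofuran-6-ol | Oc1ccc([C@H]2Oc3cc(O)cc([C@@H]4[C@H](c5cc(O)cc(O)c5)[C@@H](c5ccc(O)cc5)O[C@H]4c4ccc(O)cc4)c3[C@@H]2c2cc(O)c3c(c2)[C@@H](c2cc(O)cc(O)c2)[C@H](c2ccc(O)cc2)O3)cc1 | target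

**Totals**
Total step count: 15. Longest linear sequence: 11 steps (1, 2, 3, 4, 5, 6, 11, 12, 13, 14, 15).

**Steps most likely to fail**

The first is step 14, the new hydroalkoxylation that closes benzofuran B. The triarylethene may resist productive protonation by the chiral acid, or the enantiocontrol may be poor. The fallback closes this ring before the fragments are joined and takes its configuration from a resolution. It sets out from 16: Bu4NF/AcOH gives the free bromo-triarylethene F1. Trifluoroacetic acid in CH2Cl2 closes it (the known acid cyclisation of 2-hydroxystilbenes) to the racemic trans dihydrobenzofuran, which is resolved on a chiral phase into the (2R,3R) bromo-benzofuran F2 and the discarded (2S,3S) bromo-benzofuran F3. TBSCl/imidazole on F2 gives the silylated bromo-benzofuran F4. t-BuLi gives the benzofuranyl-lithium F5 and ZnCl2 the benzofuranyl-zinc chloride F6, which is coupled with 21 under Pd(P(t-Bu)3)2 to the silylated mono-alkene F7. Bu4NF/AcOH then gives 26, where the route is rejoined.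

The second is step 15, the same new method on the more hindered alkene next to the oxolane, where the acid may also open the oxolane. The fallback replaces the catalytic protonation by hydroboration and an SN1 ring closure. It sets out from 27: TBSCl/imidazole gives the fully silylated mono-alkene F8. BH3·SMe2 then NaBO3·4H2O gives the silylated secondary alcohol F9, by syn addition with boron at the less substituted carbon; the face is chosen by the substrate and isomers are separated. Bu4NF/AcOH gives the polyphenol alcohol F10. Pyridinium p-toluenesulfonate in MeCN then closes benzofuran A by cyclodehydration through the para-quinone methide, trans to the fixed C3, and the route is rejoined at 28 after HPLC.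

The third is step 12, the Negishi coupling at a congested vinyl bromide, where lithiation side reactions or slow coupling are the worry. The fallback avoids the organolithium and uses an isolable boron nucleophile. It sets out from 16: B2pin2, PdCl2(dppf) and KOAc in dioxane give the pinacol boronate F11. Suzuki–Miyaura coupling with 21 (Pd(OAc)2, 2-dicyclohexylphosphino-2′,6′-dimethoxybiphenyl, CsF, dioxane, 80 °C) gives 24, where the route is rejoined.

**Further compounds**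
F1 | step 14 | (E)-5-bromo-3-[1-(3,5-dihydroxyphenyl)-2-(4-hydroxyphenyl)ethenyl]benzene-1,2-diol | Brc1cc(O)c(O)c(/C(c2cc(O)cc(O)c2)=C/c2ccc(O)cc2)c1
F2 | step 14 | (2R,3R)-5-bromo-3-(3,5-dihydroxyphenyl)-2-(4-hydroxyphenyl)-2,3-dihydro-1-benzofuran-7-ol | Brc1cc(O)c2c(c1)[C@@H](c1cc(O)cc(O)c1)[C@H](c1ccc(O)cc1)O2
F3 | step 14 | (2S,3S)-5-bromo-3-(3,5-dihydroxyphenyl)-2-(4-hydroxyphenyl)-2,3-dihydro-1-benzofuran-7-ol (discarded enantiomer) | Brc1cc(O)c2c(c1)[C@H](c1cc(O)cc(O)c1)[C@@H](c1ccc(O)cc1)O2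
F4 | step 14 | (2R,3R)-5-bromo-7-(TBSO)-3-[3,5-bis(TBSO)phenyl]-2-[4-(TBSO)phenyl]-2,3-dihydro-1-benzofuran | Brc1cc(O[Si](C)(C)C(C)(C)C)c2c(c1)[C@@H](c1cc(O[Si](C)(C)C(C)(C)C)cc(O[Si](C)(C)C(C)(C)C)c1)[C@H](c1ccc(O[Si](C)(C)C(C)(C)C)cc1)O2
F5 | step 14 | benzofuran-5-yl-lithium from F4 | [Li]c1cc(O[Si](C)(C)C(C)(C)C)c2c(c1)[C@@H](c1cc(O[Si](C)(C)C(C)(C)C)cc(O[Si](C)(C)C(C)(C)C)c1)[C@H](c1ccc(O[Si](C)(C)C(C)(C)C)cc1)O2
F6 | step 14 | benzofuran-5-yl-zinc chloride from F4 | Cl[Zn]c1cc(O[Si](C)(C)C(C)(C)C)c2c(c1)[C@@H](c1cc(O[Si](C)(C)C(C)(C)C)cc(O[Si](C)(C)C(C)(C)C)c1)[C@H](c1ccc(O[Si](C)(C)C(C)(C)C)cc1)O2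
F7 | step 14 | silylated mono-alkene: 26 with its ten OH groups as TBSO | O=C(Oc1ccc(/C=C(/c2c(O[Si](C)(C)C(C)(C)C)cc(O[Si](C)(C)C(C)(C)C)cc2[C@@H]2[C@H](c3cc(O[Si](C)(C)C(C)(C)C)cc(O[Si](C)(C)C(C)(C)C)c3)[C@@H](c3ccc(O[Si](C)(C)C(C)(C)C)cc3)O[C@H]2c2ccc(O[Si](C)(C)C(C)(C)C)cc2)c2cc(O[Si](C)(C)C(C)(C)C)c3c(c2)[C@@H](c2cc(O[Si](C)(C)C(C)(C)C)cc(O[Si](C)(C)C(C)(C)C)c2)[C@H](c2ccc(O[Si](C)(C)C(C)(C)C)cc2)O3)cc1)c1ccccc1
F8 | step 15 | fully silylated mono-alkene: 27 with its eleven OH groups as TBSO | CC(C)(C)[Si](C)(C)Oc1ccc(/C=C(/c2c(O[Si](C)(C)C(C)(C)C)cc(O[Si](C)(C)C(C)(C)C)cc2[C@@H]2[C@H](c3cc(O[Si](C)(C)C(C)(C)C)cc(O[Si](C)(C)C(C)(C)C)c3)[C@@H](c3ccc(O[Si](C)(C)C(C)(C)C)cc3)O[C@H]2c2ccc(O[Si](C)(C)C(C)(C)C)cc2)c2cc(O[Si](C)(C)C(C)(C)C)c3c(c2)[C@@H](c2cc(O[Si](C)(C)C(C)(C)C)cc(O[Si](C)(C)C(C)(C)C)c2)[C@H](c2ccc(O[Si](C)(C)C(C)(C)C)cc2)O3)cc1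
F9 | step 15 | silylated secondary alcohol: F8 with H added at the diaryl carbon (configuration as C3 of benzofuran A) and OH at the carbon bearing the 4-(TBSO)phenyl group (carbinol epimers) | CC(C)(C)[Si](C)(C)Oc1ccc(cc1)C(O)[C@H](c1c(O[Si](C)(C)C(C)(C)C)cc(O[Si](C)(C)C(C)(C)C)cc1[C@@H]1[C@H](c2cc(O[Si](C)(C)C(C)(C)C)cc(O[Si](C)(C)C(C)(C)C)c2)[C@@H](c2ccc(O[Si](C)(C)C(C)(C)C)cc2)O[C@H]1c1ccc(O[Si](C)(C)C(C)(C)C)cc1)c1cc(O[Si](C)(C)C(C)(C)C)c2c(c1)[C@@H](c1cc(O[Si](C)(C)C(C)(C)C)cc(O[Si](C)(C)C(C)(C)C)c1)[C@H](c1ccc(O[Si](C)(C)C(C)(C)C)cc1)O2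
F10 | step 15 | polyphenol alcohol: F9 with all TBSO groups as OH | Oc1ccc(cc1)C(O)[C@H](c1c(O)cc(O)cc1[C@@H]1[C@H](c2cc(O)cc(O)c2)[C@@H](c2ccc(O)cc2)O[C@H]1c1ccc(O)cc1)c1cc(O)c2c(c1)[C@@H](c1cc(O)cc(O)c1)[C@H](c1ccc(O)cc1)O2
F11 | step 12 | pinacol boronate of 16 (Bpin in place of bromine) | CC1(C)OB(OC1(C)C)c1cc(O[Si](C)(C)C(C)(C)C)c(O[Si](C)(C)C(C)(C)C)c(/C(c2cc(O[Si](C)(C)C(C)(C)C)cc(O[Si](C)(C)C(C)(C)C)c2)=C/c2ccc(O[Si](C)(C)C(C)(C)C)cc2)c1
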